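Assumption: colpol has no stereocentre, so "single enantiomer" is taken to mean the single Z geometric isomer drawn; the Z alkene is the only stereo-element to control.

## Retrosynthetic overview

1. Key disconnection: both aryl–CH2 bonds of the (Z)-but-2-ene-1,4-diyl linker are cut in one operation, a Pd-catalysed three-component Z-selective 1,4-diarylation of butadiene that also sets the alkene geometry.
2. Ring A partner: hydroquinone (1) → 4-methoxyphenol (2) → 2-iodophenol 3 → pivalate 4 → bromo-iodo-arene 5 (I is the coupling handle, Br is kept).
3. Ring B partner: resorcinol (6) → tribromide 7 → 2-bromoresorcinol (8) → dipivalate 9 → C5 boronate 10 by Ir C–H borylation.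
4. Union and end game: 5 + butadiene (11) + 10 → tris-pivalate 12 → colpol (13) by one global ester cleavage.
5. No ring is formed: both benzene rings come intact from 1 and 6 and are only substituted.

## Route

**Step 1**
Reactants: 1 hydroquinone (benzene-1,4-diol)
Product: 2 4-methoxyphenol
Conditions: MeOH (solvent), H2SO4 (1 equiv), NaNO2 (10 mol %), rt
Reagents that add atoms: methanol, CO
Why: Acid/NOx-catalysed quinone–hydroquinone redox mono-etherification (MeOH adds to the transient protonated quinone and the hemiketal is reduced by more hydroquinone); it stops at the mono-ether because 2 cannot re-enter the quinone cycle.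

**Step 2**
Reactants: 2 4-methoxyphenol
Product: 3 2-iodo-4-methoxyphenol
Conditions: NIS (1.0 equiv), TsOH·H2O (10 mol %), MeCN, 0 °C → rt
Reagents that add atoms: N-iodosuccinimide, O=C1CCC(=O)N1I
Why: Electrophilic aromatic iodination goes ortho to the free OH, the strongest donor, because its para position is blocked.

**Step 3**
Reactants: 3 2-iodo-4-methoxyphenol
Product: 4 2-iodo-4-methoxyphenyl pivalate
Conditions: PivCl (1.2 equiv), Et3N, DMAP (5 mol %), CH2Cl2, 0 °C → rt
Reagents that add atoms: pivaloyl chloride, CC(C)(C)C(Cl)=O
Why: O-acylation; the pivalate switches off the directing power of the phenol oxygen for step 4, prevents phenoxide capture of the π-allyl in step 9, and tolerates mild base.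

**Step 4**
Reactants: 4 2-iodo-4-methoxyphenyl pivalate
Product: 5 5-bromo-2-iodo-4-methoxyphenyl pivalate (Br ortho to OMe and para to I)
Conditions: Br2 (1.05 equiv), NaOAc, AcOH, rt, dark
Reagents that add atoms: bromine, BrBr
Why: Electrophilic aromatic bromination is now controlled by OMe; of its two ortho positions, C3 is wedged between I and OMe, so Br enters C5 (also para to I).

**Step 5**
Reactants: 6 resorcinol (benzene-1,3-diol)
Product: 7 2,4,6-tribromobenzene-1,3-diol
Conditions: Br2 (3.1 equiv), CHCl3, 0 °C → rt
Reagents that add atoms: bromine, BrBr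
Why: Exhaustive electrophilic bromination of the three doubly activated positions (2, 4, 6) of resorcinol.

**Step 6**
Reactants: 7 2,4,6-tribromobenzene-1,3-diol
Product: 8 2-bromobenzene-1,3-diol (2-bromoresorcinol)
Conditions: Na2SO3 (2.5 equiv), NaOH, H2O/MeOH, rt; then HCl to pH 2
Reagents that add atoms: none
Why: Known selective reductive hydrodebromination of polybromophenols; sulfite removes the 4- and 6-bromines via the C-protonated keto tautomers and leaves the bromine flanked by both oxygens.

**Step 7**
Reactants: 8 2-bromobenzene-1,3-diol
Product: 9 2-bromo-1,3-phenylene bis(pivalate)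
Conditions: PivCl (2.5 equiv), Et3N, DMAP (10 mol %), CH2Cl2, 0 °C → rt
Reagents that add atoms: pivaloyl chloride, CC(C)(C)C(Cl)=O
Why: Double O-acylation gives base-tolerant esters that are removed together with the ring A pivalate at the end.

**Step 8**
Reactants: 9 2-bromo-1,3-phenylene bis(pivalate)
Product: 10 2-bromo-5-(4,4,5,5-tetramethyl-1,3,2-dioxaborolan-2-yl)-1,3-phenylene bis(pivalate) (Bpin para to Br)
Conditions: [Ir(OMe)(cod)]2 (1.5 mol %), dtbpy (3 mol %), B2pin2 (1.0 equiv), THF, 60 °C
Reagents that add atoms: bis(pinacolato)diboron, CC1(C)OB(OC1(C)C)B1OC(C)(C)C(C)(C)O1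
Why: Sterically governed Ir-catalysed aromatic C–H borylation; C5 is the only C–H without an ortho substituent, and the Ir-boryl catalyst leaves Ar–Br and esters untouched.

**Step 9**
Reactants: 5 5-bromo-2-iodo-4-methoxyphenyl pivalate (1.0 equiv); 11 buta-1,3-diene (5 equiv, 2 M in THF); 10 the ring B pinacol boronate (1.3 equiv)
Product: 12 (Z)-5-bromo-2-[4-(4-bromo-3,5-bis(pivaloyloxy)phenyl)but-2-en-1-yl]-4-methoxyphenyl pivalate
Conditions: Pd2(dba)3 (2.5 mol %), neocuproine (2,9-dimethyl-1,10-phenanthroline, 6 mol %), AgF (2.2 equiv), DMA/THF, 25 °C, dark, sealed vessel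
Reagents that add atoms: none
Why: Proposed new method: a Pd/2,9-disubstituted-phenanthroline-catalysed, Z-selective three-component 1,4-diarylation of butadiene (Heck-type carbopalladation followed by Suzuki–Miyaura termination). (N,N)Pd(0) should insert into the C–I bond of 5 at 25 °C but not into either hindered C–Br bond. AgF removes iodide, so the cationic aryl-Pd adds to C1 of butadiene and gives a 1-(arylmethyl)-π-allyl. The 2,9-methyl groups of the ligand clash with a syn substituent, so π–σ–π equilibration favours the anti π-allyl. Fluoride-assisted transmetalation of 10 and C–C reductive elimination from the less hindered primary σ-allyl then give the linear 1,4-product with the Z alkene. The closest known chemistry is Pd-catalysed 1,2-diarylation and E-selective 1,4-divinylation of 1,3-dienes with aryl/vinyl electrophiles plus organoborons, together with the known anti-π-allyl (Z-olefin) preference of 2,9-dialkylphenanthroline–Pd allyl complexes in allylic alkylation.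

**Step 10**
Reactants: 12 the tris-pivalate
Product: 13 colpol, 2-bromo-5-[(2Z)-4-(4-bromo-2-hydroxy-5-methoxyphenyl)but-2-en-1-yl]benzene-1,3-diol
Conditions: NaOMe (4 equiv), degassed MeOH/THF, 0 °C → rt, Ar; then AcOH, aq NH4Cl
Reagents that add atoms: none
Why: Base-mediated methanolysis (transesterification) of the three aryl pivalates; the conditions are too mild to isomerise the skipped Z alkene or to touch the aryl bromides and the methyl ether.

## Compound list

1 | hydroquinone | Oc1ccc(O)cc1 | starting material
2 | 4-methoxyphenol | COc1ccc(O)cc1 | intermediate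
3 | 2-iodo-4-methoxyphenol | COc1ccc(O)c(I)c1 | intermediate
4 | 2-iodo-4-methoxyphenyl pivalate | COc1ccc(OC(=O)C(C)(C)C)c(I)c1 | intermediate
5 | 5-bromo-2-iodo-4-methoxyphenyl pivalate | COc1cc(I)c(OC(=O)C(C)(C)C)cc1Br | intermediate
6 | resorcinol | Oc1cccc(O)c1 | starting material
7 | 2,4,6-tribromobenzene-1,3-diol | Oc1c(Br)cc(Br)c(O)c1Br | intermediate
8 | 2-bromobenzene-1,3-diol | Oc1cccc(O)c1Br | intermediate
9 | 2-bromo-1,3-phenylene bis(pivalate) | CC(C)(C)C(=O)Oc1cccc(OC(=O)C(C)(C)C)c1Br | intermediate
10 | 2-bromo-5-(pinacolboryl)-1,3-phenylene bis(pivalate) | CC(C)(C)C(=O)Oc1cc(B2OC(C)(C)C(C)(C)O2)cc(OC(=O)C(C)(C)C)c1Br | intermediate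
11 | buta-1,3-diene | C=CC=C | starting material
12 | (Z)-5-bromo-2-[4-(4-bromo-3,5-bis(pivaloyloxy)phenyl)but-2-en-1-yl]-4-methoxyphenyl pivalate | COc1cc(C/C=C\Cc2cc(OC(=O)C(C)(C)C)c(Br)c(OC(=O)C(C)(C)C)c2)c(OC(=O)C(C)(C)C)cc1Br | intermediate
13 | colpol | COc1cc(C/C=C\Cc2cc(O)c(Br)c(O)c2)c(O)cc1Br | target

## Summary

Total step count: 10.
Longest linear sequence: 6 (steps 1–4, 9, 10; the ring B branch, steps 5–8, 9, 10, is equally long).

Steps most likely to fail:

1. **Step 9 (proposed new three-component Z-selective 1,4-diarylation).** Risks are 1,2- versus 1,4-addition, E/Z ratio, direct biaryl Suzuki coupling and Heck diene formation. Fallback (known chemistry): convert each fragment into an allylarene — 5 with allyltributylstannane (Stille, Pd(PPh3)4, selective at C–I) and 10 with allyl bromide (Pd-catalysed allyl–aryl Suzuki coupling). Then join them by Z-selective olefin cross-metathesis with a cyclometalated Ru Z-selective catalyst, using the ring B allylarene in excess, and finish with step 10.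
2. **Step 4 (bromination of the iodo-arene).** Risks are regiochemistry and halogen scrambling. Fallback: change the order of functionalisation — brominate 4-methoxyphenyl pivalate first (no iodine present), cleave the ester, use the free OH to direct NIS iodination to the unhindered ortho position of 3-bromo-4-methoxyphenol, then re-pivaloylate to reach 5.
3. **Step 6 (selective hydrodebromination to 2-bromoresorcinol).** Risks are over- or under-reduction. Fallback: directed ortho-metalation instead — resorcinol bis(MOM) ether, n-BuLi (lithiation at C2 between the two OMOM groups), BrCF2CF2Br quench, then Ir borylation as in step 8. The MOM groups are then removed with HCl/MeOH after the pivalate cleavage.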